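**Retrosynthetic overview**
- Vernolide-B ← 13-O-acetylation and selective C2=C3 reduction of its 2,3-didehydro-13-ol.
- That macrocycle ← one key operation on an acyclic furan–butenolide: intramolecular furan Diels–Alder (dearomatisation, closes a 6-ring, sets C4), then Grob-type fragmentation of the C1–C6 bond with loss of tosylate and MeOH capture at C1. This expands the 6-ring to the 1,4-oxygen-bridged 10-ring and gives the methyl ketal and the 5E-ylidene butenolide.
- Key-step substrate ← tigloylation and γ-formylation/O-tosylation (adds C5) of a secondary alcohol made by Nozaki–Hiyama–Kishi coupling (C7–C8) of a furyl aldehyde with a 4-bromobutenolide.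
- Furyl aldehyde ← 2-methylfuran + crotonaldehyde (organocatalytic Friedel–Crafts, sets C10). Bromobutenolide ← desymmetrising Pd cyclocarbonylation of (E)-2,3-dibromobut-2-ene-1,4-diol.
- Ring order: butenolide → (furan supplied) → transient cyclohexane/7-oxanorbornene → 10-membered carbocycle with the tetrahydrofuran ketal bridge.

Assumption: the target is exactly the given SMILES, i.e. (1S,4R,8S,10R), 5E, tiglate ester. Hirsutinolide numbering is used: C1 ketal carbon, C4 quaternary ether carbon, C5=C6 ylidene, C6–O lactone, C7=C11, C8 O-tigloyl, C10 CH(CH3), C12 C=O, C13 CH2OAc.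

**Step 1**
Reactants: 1, 2-methylfuran; 2, (E)-crotonaldehyde
Product: 3, (R)-3-(5-methylfuran-2-yl)butanal
Conditions: 1 (3 equiv), (2S,5S)-5-benzyl-2-tert-butyl-3-methylimidazolidin-4-one·TFA (20 mol%), CH2Cl2/i-PrOH, −40 °C
Reagents that add atoms: none
Why: Iminium-catalysed enantioselective Friedel–Crafts conjugate addition at the only free α-position of the furan; the catalyst's benzyl arm shields one face of the (E)-iminium and sets C10 as R (the R sense with this catalyst enantiomer is assigned by analogy with indole/pyrrole additions; use the enantiomeric catalyst if it proves opposite).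

**Step 2**
Reactants: 4, (E)-2,3-dibromobut-2-ene-1,4-diol
Product: 5, 4-bromo-3-(hydroxymethyl)furan-2(5H)-one
Conditions: Pd(OAc)2 (3 mol%), Xantphos, CO (1 atm), i-Pr2NEt, MeCN, 60 °C, stopped at about 60% conversion (4 recovered)
Reagents that add atoms: carbon monoxide, [C-]#[O+]
Why: Pd-catalysed cyclocarbonylation of a γ-hydroxy vinyl bromide, in which the acyl-Pd is captured by the cis CH2OH; 4 is C2-symmetric, so insertion at either C–Br gives the same butenolide, and partial conversion limits a second carbonylation.

**Step 3**
Reactants: 5
Product: 6, 4-bromo-3-{[(triethylsilyl)oxy]methyl}furan-2(5H)-one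
Conditions: TESCl, imidazole, CH2Cl2, 0 °C
Reagents that add atoms: chlorotriethylsilane, CC[Si](Cl)(CC)CC
Why: Routine silylation of the primary alcohol; a silyl ether, unlike an acetate, cannot be expelled from the butenolide dienolate formed in step 6.

**Step 4**
Reactants: 3; 6
Product: 7, 4-[(1S,3R)-1-hydroxy-3-(5-methylfuran-2-yl)butyl]-3-{[(triethylsilyl)oxy]methyl}furan-2(5H)-one
Conditions: CrCl2 (10 mol%), chiral sulfonamide ligand (enantiomer giving 8S), NiCl2·(2,9-dimethylphenanthroline) (2 mol%), Mn, Cp2ZrCl2, LiCl, MeCN, rt
Reagents that add atoms: none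
Why: Catalytic asymmetric Nozaki–Hiyama–Kishi addition of the activated β-bromo-enoate to the aldehyde forms C7–C8 in the presence of lactone, silyl ether and furan; C8 (S) is set by the chiral Cr catalyst because C10 is too remote, and any 8R epimer can be converged in step 5 by Mitsunobu esterification with tiglic acid.

**Step 5**
Reactants: 7; 8, tigloyl chloride [(E)-2-methylbut-2-enoyl chloride]
Product: 9, (1S,3R)-3-(5-methylfuran-2-yl)-1-(5-oxo-4-{[(triethylsilyl)oxy]methyl}-2,5-dihydrofuran-3-yl)butyl (E)-2-methylbut-2-enoate
Conditions: pyridine, DMAP (cat.), CH2Cl2, 0 °C → rt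
Reagents that add atoms: none beyond 8
Why: DMAP-catalysed O-acylation with retention at C8; the ester also stops O8 from competing with MeOH for the C1 oxocarbenium in step 7.

**Step 6**
Reactants: 9
Product: 10, the tiglate 9 carrying an exocyclic (tosyloxy)methylidene at the butenolide γ-carbon (C5H(OTs)=C6; Z major, either isomer usable)
Conditions: LiHMDS (2.1 equiv), THF, −78 °C; HCO2CH2CF3, −78 → −40 °C; then Ts2O, −78 → 0 °C
Reagents that add atoms: 2,2,2-trifluoroethyl formate, O=COCC(F)(F)F (supplies C5 and its O); p-toluenesulfonic anhydride, Cc1ccc(cc1)S(=O)(=O)OS(=O)(=O)c1ccc(C)cc1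
Why: Claisen-type γ-formylation through the 2-oxidofuran dienolate (the α-carbon is quaternary, so only the γ-formyl product is deprotonated to a stable vinylogous enolate), then O-sulfonylation on the formyl oxygen to give the enol tosylate; no stereocentre is made.

**Step 7 (key step)**
Reactants: 10
Product: 11, (1R,4R,8S,10R)-1,4-epoxy-13-hydroxy-1-methoxy-8-tigloyloxygermacra-2,5E,7(11)-trien-6,12-olide (2,3-didehydro-13-O-desacetyl vernolide-B; same spatial arrangement as the target, the C1 descriptor changes only through CIP priorities)
Conditions: MeOH (0.01 M), 2,6-lutidine (2 equiv), 65 °C, sealed tube, 24–48 h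
Reagents that add atoms: methanol, CO
Why: Proposed new method: on heating, the 2,5-dialkylfuran adds across the exocyclic C5=C6 enol-tosylate alkene (δ-terminus of the dienoate) in an intramolecular furan Diels–Alder reaction whose four-atom tether fixes the regiochemistry (C1–C6 closes a cyclohexane, C5 bonds to the methyl-bearing C4); the 7-oxanorbornene contains an O(bridge)–C1–C6–C5–OTs Grob array, so the C1–C6 bond heterolyses (C6 leaves as the aromatic 2-oxidofuran), tosylate is expelled to give the C5=C6 ylidene lactone, and the C1 oxocarbenium is captured by MeOH on the face opposite the carbon bridge, expanding the 6-ring to the oxygen-bridged 10-ring; C4 (R) is set in the exo, chair-like cycloaddition transition state in which the cis C10-Me and C8-OTig are both equatorial, C1 follows because only the cis-bridged ketal is geometrically reasonable (and it can equilibrate), and the ring forces C4 and C7 cis on C5=C6 (5E); the lutidinium tosylate released cleaves the primary TES ether in the same pot; closest known reaction types are the intramolecular Diels–Alder reaction of 2-alkylfurans with tethered activated alkenes, Grob fragmentation of γ-sulfonyloxy ethers, and addition–elimination at β-sulfonyloxy enoates.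

**Step 8**
Reactants: 11
Product: 12, (1S,4R,8S,10R)-1,4-epoxy-13-hydroxy-1-methoxy-8-tigloyloxygermacra-5E,7(11)-dien-6,12-olide (13-O-desacetyl vernolide-B)
Conditions: 2-nitrobenzenesulfonyl hydrazide, Et3N, CH2Cl2, rt (diimide, added portionwise)
Reagents that add atoms: none (hydrogen only)
Why: Diimide transfer hydrogenation reduces the unconjugated cis-disubstituted C2=C3 in preference to the conjugated tri- and tetrasubstituted alkenes (tiglate, C5=C6, C7=C11) and causes no allylic C–O hydrogenolysis; no stereocentre changes.

**Step 9**
Reactants: 12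
Product: 13, vernolide-B
Conditions: Ac2O, pyridine, DMAP (cat.), CH2Cl2, 0 °C
Reagents that add atoms: acetic anhydride, CC(=O)OC(C)=O
Why: Acetylation of the only free (primary allylic) hydroxyl; there is no γ-H left on the ylidene lactone, so the C13 acetate is stable.

**Compound list**
1 | 2-methylfuran | Cc1ccco1 | starting material
2 | (E)-crotonaldehyde | C/C=C/C=O | starting material
3 | (R)-3-(5-methylfuran-2-yl)butanal | C[C@H](CC=O)c1ccc(C)o1 | intermediate
4 | (E)-2,3-dibromobut-2-ene-1,4-diol | OC/C(Br)=C(\Br)CO | starting material
5 | 4-bromo-3-(hydroxymethyl)furan-2(5H)-one | O=C1OCC(Br)=C1CO | intermediate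
6 | 4-bromo-3-{[(triethylsilyl)oxy]methyl}furan-2(5H)-one | O=C1OCC(Br)=C1CO[Si](CC)(CC)CC | intermediate
7 | 4-[(1S,3R)-1-hydroxy-3-(5-methylfuran-2-yl)butyl]-3-{[(triethylsilyl)oxy]methyl}furan-2(5H)-one | O[C@@H](C[C@@H](C)c1ccc(C)o1)C2=C(CO[Si](CC)(CC)CC)C(=O)OC2 | intermediate
8 | tigloyl chloride | C/C=C(\C)C(Cl)=O | starting material
9 | C8 tiglate of 7 | C/C=C(\C)C(=O)O[C@@H](C[C@@H](C)c1ccc(C)o1)C2=C(CO[Si](CC)(CC)CC)C(=O)OC2 | intermediate
10 | 9 with γ-(tosyloxy)methylidene on the butenolide (Z shown) | C/C=C(\C)C(=O)O[C@@H](C[C@@H](C)c1ccc(C)o1)C2=C(CO[Si](CC)(CC)CC)C(=O)O/C2=C\OS(=O)(=O)c3ccc(C)cc3 | intermediate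
11 | 2,3-didehydro-13-O-desacetyl vernolide-B | C/C=C(\C)C(=O)O[C@H]1C[C@@H](C)[C@]2(OC)C=C[C@](C)(/C=C3/OC(=O)C(CO)=C31)O2 | intermediate
12 | 13-O-desacetyl vernolide-B | C/C=C(\C)C(=O)O[C@H]1C[C@@H](C)[C@]2(OC)CC[C@](C)(/C=C3/OC(=O)C(CO)=C31)O2 | intermediate
13 | vernolide-B | C/C=C(\C)C(=O)O[C@H]1C[C@@H](C)[C@]2(OC)CC[C@](C)(/C=C3/OC(=O)C(COC(C)=O)=C31)O2 | target

**Totals**
Total steps: 9. Longest linear sequence: 8 (steps 2–9 from 4; 7 from 1).

**Three steps most likely to fail, with fallbacks**
1. Step 7 (Diels–Alder/Grob cascade). The cycloaddition may be too slow or unfavourable, fragmentation may not follow, or the wrong furan face may react. Fallback: abandon ring expansion and close the 10-ring at C7–C8 instead. Join C4–C5 intermolecularly by oxidising the furan of 3 (aldehyde masked as its acetal) to the 2,5-dimethoxy bis-ketal, hydrogenating, and substituting the C4 ketal (TMSOTf) with a C5 vinylsilane of the bromobutenolide; then unmask the aldehyde and run an intramolecular NHK macrocyclisation.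
2. Step 6 (one-pot γ-formylation/O-tosylation next to a tiglate). Risks are O- versus C-selectivity, sulfonylation on the lactone oxygen, and base damage to the ester. Fallback: use amide-acetal chemistry without strong base. Condense 9 with tert-butoxybis(dimethylamino)methane to the γ-(dimethylaminomethylidene) lactone, hydrolyse to the hydroxymethylidene lactone and sulfonylate (Ts2O, Et3N); this costs one extra step.
3. Step 2 (carbonylative desymmetrisation). Risks are a second carbonylation to the bis-lactone and debromination to butynediol. Fallback: build 6 from an allenoate. Hydroxymethylate ethyl buta-2,3-dienoate (CH2O, DABCO), silylate, then CuBr2 bromolactonisation to the 4-bromobutenolide; this costs one extra step.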